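**Retrosynthetic overview**
- The target is a 2-formylpyrrole with an unbranched C21 chain on ring carbon C5 (chain numbered C1′ at the ring to C21′ at the methyl). It has no stereocentres, and the pyrrole ring is bought intact, so no ring is formed.
- Key disconnection: C10′–C11′. Both carbons are unmasked as primary radicals from carboxylic acids and joined by a nickel-electrocatalytic doubly decarboxylative cross-coupling of two N-hydroxyphthalimide esters (like-polarity union of two fatty-acid termini).
- Enabling feature: C10′ and C11′ lie in a bare polymethylene chain, each flanked only by CH2 groups and ten methylenes from the ring, so each is simply the α-carbon of a plain fatty acid. The N1–C2(–CHO) vinylogous formamide unit of the ring is electron-poor and remote, and should stay a spectator.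
- Second disconnection: ring C5–C1′, by Pd/norbornene C5–H alkylation of 1H-pyrrole-2-carbaldehyde with methyl 11-bromoundecanoate, followed by ester hydrolysis and activation.

Key step: step 5

Remark on the chemistry: no stereocentre is present, so no stereocontrol is required. The cross-coupling partner derived from dodecanoic acid is used in excess because it is the cheap one.

**Step 1**
Reactants: 1 1H-pyrrole-2-carbaldehyde; 2 methyl 11-bromoundecanoate (2 equiv)
Product: 3 methyl 11-(5-formyl-1H-pyrrol-2-yl)undecanoate
Conditions: PdCl2(MeCN)2 (10 mol%), norbornene (2 equiv), KHCO3 (3 equiv), DMA, 90 °C, air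
Reagents that add atoms: none
Why: Catellani-type Pd(II)/norbornene C–H alkylation of an electron-poor N–H pyrrole, in which N-palladation and norbornene insertion steer palladation to the only free position next to nitrogen (C5), the primary bromide adds oxidatively to the palladacycle, and reductive elimination with norbornene extrusion should deliver the 5-alkyl product while the weak base keeps N-alkylation slow.

**Step 2**
Reactants: 3 methyl 11-(5-formyl-1H-pyrrol-2-yl)undecanoate
Product: 4 11-(5-formyl-1H-pyrrol-2-yl)undecanoic acid
Conditions: LiOH·H2O (3 equiv), THF/MeOH/H2O, rt; then 1 M HCl to pH 3, 0 °C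
Reagents that add atoms: lithium hydroxide, [Li+].[OH-]
Why: Standard ester saponification; the non-enolisable, vinylogous-amide-type formyl group should be inert to hydroxide at room temperature.

**Step 3**
Reactants: 4 11-(5-formyl-1H-pyrrol-2-yl)undecanoic acid
Product: 5 1,3-dioxoisoindolin-2-yl 11-(5-formyl-1H-pyrrol-2-yl)undecanoate
Conditions: N-hydroxyphthalimide (1.1 equiv), DIC (1.1 equiv), DMAP (0.1 equiv), CH2Cl2, 0 °C to rt
Reagents that add atoms: N-hydroxyphthalimide, O=C1c2ccccc2C(=O)N1O
Why: Carbodiimide (Steglich-type) esterification of the acid with the acidic N-hydroxy imide, in which the weakly nucleophilic pyrrole N–H and the aldehyde should not compete.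

**Step 4**
Reactants: 6 dodecanoic acid
Product: 7 1,3-dioxoisoindolin-2-yl dodecanoate
Conditions: N-hydroxyphthalimide (1.05 equiv), DIC (1.1 equiv), DMAP (0.1 equiv), CH2Cl2, rt
Reagents that add atoms: N-hydroxyphthalimide, O=C1c2ccccc2C(=O)N1O
Why: The same carbodiimide esterification on a simple fatty acid, giving a crystalline redox-active ester.

**Step 5**
Reactants: 5 1,3-dioxoisoindolin-2-yl 11-(5-formyl-1H-pyrrol-2-yl)undecanoate (1 equiv); 7 1,3-dioxoisoindolin-2-yl dodecanoate (3 equiv)
Product: 10 5-henicosyl-1H-pyrrole-2-carbaldehyde, via undecyl radical 8 (not isolated), via 10-(5-formyl-1H-pyrrol-2-yl)decyl radical 9 (not isolated)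
Conditions: NiCl2·6H2O (20 mol%), 2,6-bis(pyrazol-1-yl)pyridine (20 mol%), AgNO3 (0.3 equiv), NMP, undivided cell, Mg(+)/RVC(−), constant current (ca. 2.5–3 F/mol), rt
Reagents that add atoms: none
Why: Single-electron reduction of each N-acyloxyphthalimide (by low-valent nickel or at the silver-nanoparticle-coated cathode) should give a radical anion that fragments to phthalimide anion, CO2 and an unstabilised primary radical (8 from 7, 9 from 5); nickel captures one radical, then the other, and the dialkylnickel(III) species reductively eliminates the C10′–C11′ bond. The closest known reaction type is the nickel-electrocatalytic doubly decarboxylative C(sp3)–C(sp3) coupling of two primary redox-active esters, a reductive and functional-group-tolerant relative of the mixed Kolbe electrolysis. No ring is closed and no stereocentre is created. The step needs cross- over homo-selectivity, which is secured statistically by the three-fold excess of 7; the expected homodimers (docosane and a bis-pyrrole dialdehyde) differ strongly in polarity from 10 and should be removed by chromatography. It also needs chemoselectivity for the two ester termini: the activated esters are reduced at far milder potential than the formylpyrrole, the nucleophilic primary radicals have no affinity for the remote vinylogous formamide ring, and the tridentate ligand disfavours β-hydride elimination from the alkylnickel intermediates.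

**Compound list**
1 | 1H-pyrrole-2-carbaldehyde | O=Cc1ccc[nH]1 | starting material
2 | methyl 11-bromoundecanoate | COC(=O)CCCCCCCCCCBr | starting material
3 | methyl 11-(5-formyl-1H-pyrrol-2-yl)undecanoate | COC(=O)CCCCCCCCCCc1ccc(C=O)[nH]1 | intermediate
4 | 11-(5-formyl-1H-pyrrol-2-yl)undecanoic acid | O=Cc1ccc(CCCCCCCCCCC(=O)O)[nH]1 | intermediate
5 | 1,3-dioxoisoindolin-2-yl 11-(5-formyl-1H-pyrrol-2-yl)undecanoate | O=Cc1ccc(CCCCCCCCCCC(=O)ON2C(=O)c3ccccc3C2=O)[nH]1 | intermediate
6 | dodecanoic acid (lauric acid) | CCCCCCCCCCCC(=O)O | starting material
7 | 1,3-dioxoisoindolin-2-yl dodecanoate | CCCCCCCCCCCC(=O)ON1C(=O)c2ccccc2C1=O | intermediate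
8 | undecyl radical | CCCCCCCCCC[CH2] | intermediate
9 | 10-(5-formyl-1H-pyrrol-2-yl)decyl radical | O=Cc1ccc(CCCCCCCCC[CH2])[nH]1 | intermediate
10 | 5-henicosyl-1H-pyrrole-2-carbaldehyde (CNP0186753.0) | CCCCCCCCCCCCCCCCCCCCCc1ccc(C=O)[nH]1 | target

**Step count**
Total steps: 5. Longest linear sequence: 4 (steps 1, 2, 3, 5); step 4 is a one-step branch.

**Steps most likely to fail**

1. Step 5 (key step). What may go wrong: homocoupling may dominate over cross-coupling; the alkylnickel or radical intermediates may be quenched by hydrogen transfer (hydrodecarboxylation) or lose hydride to give alkenes; the formyl group or the N–H may interfere with low-valent nickel at the cathode.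
Fallback: the same C10′–C11′ bond is made by classical anodic radical coupling before the heterocycle is present. It sets out from 2 and 6 and returns at 10. Ester 2 is hydrolysed (aqueous HBr, AcOH, reflux) to 11-bromoundecanoic acid F1, which is also commercially available. Mixed Kolbe electrolysis of F1 with a three- to four-fold excess of 6 (Pt electrodes, MeOH, about 5–10% neutralisation with NaOMe, high current density, 40–50 °C) should give 1-bromohenicosane F2 beside docosane and 1,20-dibromoicosane. F2 is then used to alkylate C5 of 1 under the conditions of step 1, which should give 10 directly; the hydrocarbon by-product is inert there and easily removed.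

2. Step 1. What may go wrong: the relatively acidic N–H of the formylpyrrole may be alkylated in competition with C5, and C–H palladation of the deactivated ring may be sluggish.
Fallback: a Negishi sp3–sp2 cross-coupling that fixes the regiochemistry through a halogen. It sets out from 2 and returns at 4. Commercial 5-bromo-1H-pyrrole-2-carbaldehyde is N-protected (Boc2O, cat. DMAP, MeCN) to tert-butyl 2-bromo-5-formyl-1H-pyrrole-1-carboxylate F3. Zinc insertion into 2 (Zn dust, cat. I2, DMA, 80 °C) gives (11-methoxy-11-oxoundecyl)zinc bromide F4. Coupling of F4 with F3 (Pd(OAc)2, SPhos, THF/DMA, rt) should give tert-butyl 2-formyl-5-(11-methoxy-11-oxoundecyl)-1H-pyrrole-1-carboxylate F5. LiOH in THF/MeOH/H2O then removes both the methyl ester and the N-Boc group to give 4.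

3. Step 3. What may go wrong: acyl transfer from the activated ester to the pyrrole nitrogen of a second molecule (oligomerisation), rearrangement of the O-acylisourea to an N-acylurea, or hydrolysis of the activated ester during purification.
Fallback: the activated ester is avoided altogether by an alkyl–alkyl Suzuki–Miyaura coupling across the same C10′–C11′ bond. It sets out from 1 and returns at 10. Compound 1 is alkylated at C5 with excess 1,10-dibromodecane under the conditions of step 1 to give 5-(10-bromodecyl)-1H-pyrrole-2-carbaldehyde F6. Undec-1-ene is hydroborated with 9-BBN (THF, rt) to 9-undecyl-9-borabicyclo[3.3.1]nonane F7. Coupling of F6 with F7 (Pd(OAc)2, PCy3, K3PO4·H2O, THF, rt) should give 10.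

**Further compounds**
F1 | step 5 | 11-bromoundecanoic acid | OC(=O)CCCCCCCCCCBr
F2 | step 5 | 1-bromohenicosane | CCCCCCCCCCCCCCCCCCCCCBr
F3 | step 1 | tert-butyl 2-bromo-5-formyl-1H-pyrrole-1-carboxylate | CC(C)(C)OC(=O)n1c(Br)ccc1C=O
F4 | step 1 | (11-methoxy-11-oxoundecyl)zinc bromide | COC(=O)CCCCCCCCCC[Zn]Br
F5 | step 1 | tert-butyl 2-formyl-5-(11-methoxy-11-oxoundecyl)-1H-pyrrole-1-carboxylate | COC(=O)CCCCCCCCCCc1ccc(C=O)n1C(=O)OC(C)(C)C
F6 | step 3 | 5-(10-bromodecyl)-1H-pyrrole-2-carbaldehyde | O=Cc1ccc(CCCCCCCCCCBr)[nH]1
F7 | step 3 | 9-undecyl-9-borabicyclo[3.3.1]nonane | CCCCCCCCCCCB1C2CCCC1CCC2
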